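**Retrosynthetic overview** (ring numbering of the target: C1 and C4 carbonyl, C2 and C5 hydroxyl, C3 methyl, C6 chain)

1. Target ⇐ its 2,5-dimethyl ether, by hydrolysis of two vinylogous methyl esters in the last step.
2. The quinone ring, the only ring of the target, is formed in one thermal operation from a squarate-derived 4-hydroxycyclobutenone. A 4π ring opening is followed by a 6π ring closure that makes the bond between C3 (methyl-bearing) and C2 (oxygen-bearing, next to C1), then by tautomerisation. The four-membered ring is bought and consumed.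
3. Enabling feature: every ring carbon except C3 and C6 carries oxygen. C5–C6–C1–C2 (O, chain, O, O) is a squaric acid ring with one oxygen exchanged for the chain, and C3(CH3)–C4(O) is 1-methoxyallene. A C4 ring plus a C3 cumulene therefore supply all six ring atoms, all four oxygens and the methyl group at the final oxidation level.
4. The cyclobutenone comes from dimethyl squarate by two ordered additions: 1-lithio-1-methoxyallene (silyl trap), then the (Z)-pentadec-10-enyl Grignard reagent with anhydride-triggered carbonyl transposition. The order fixes which carbon bears the chain.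
5. The (Z)-alkene is set first, by Lindlar semihydrogenation of the alkyne made from hex-1-yne and 1,9-dibromononane.

Key step: step 6

Remark: the target has no stereocentre and its two hydroxyquinone tautomers are one compound. The carbinol centre of the four-membered intermediates is racemic and is erased in step 6. The carbonyl oxygen introduced in step 4 is taken to come from water on work-up.

**Step 1**
Reactants: 1 hex-1-yne; 2 1,9-dibromononane
Product: 4 15-bromopentadec-5-yne, via lithium hex-1-yn-1-ide 3 (not isolated)
Conditions: n-BuLi, THF, −78 °C; then 2 (3 equiv), DMPU, −78 °C → rt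
Reagents that add atoms: none
Why: SN2 alkylation of a lithium acetylide by a primary bromide, in which the excess of the symmetrical dibromide should hold double alkylation down and the surplus is recovered by distillation.

**Step 2**
Reactants: 4 15-bromopentadec-5-yne
Product: 5 (Z)-15-bromopentadec-5-ene
Conditions: H2 (1 atm), Pd on CaCO3 poisoned with Pb(OAc)2 (Lindlar catalyst), quinoline, hexane, rt
Reagents that add atoms: none
Why: Lindlar semihydrogenation delivers both hydrogens to one face of the alkyne on the poisoned palladium surface, which sets the (Z)-alkene, while quinoline stops over-reduction and the primary C–Br bond is left alone.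

**Step 3**
Reactants: 6 1-methoxypropa-1,2-diene (methoxyallene); 7 3,4-dimethoxycyclobut-3-ene-1,2-dione (dimethyl squarate)
Product: 10 2,3-dimethoxy-4-(1-methoxypropa-1,2-dien-1-yl)-4-(trimethylsilyloxy)cyclobut-2-en-1-one (racemic), via 1-lithio-1-methoxyallene 8 (not isolated), via lithium carbinolate 9 (not isolated)
Conditions: 6, n-BuLi, THF, −78 °C; add to 7, THF, −78 °C; TMSCl, −78 → 0 °C
Reagents that add atoms: chlorotrimethylsilane, C[Si](C)(C)Cl
Why: α-lithiation of methoxyallene, 1,2-addition of the allenyllithium to one of the two equivalent carbonyl groups of the squaric ester and O-silylation of the alkoxide (organolithium addition to a squarate with silyl trapping), so no regiochemical question arises and the new carbinol centre is racemic and later erased.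

**Step 4**
Reactants: 5 (Z)-15-bromopentadec-5-ene; 10 2,3-dimethoxy-4-(1-methoxypropa-1,2-dien-1-yl)-4-(trimethylsilyloxy)cyclobut-2-en-1-one
Product: 14 2-methoxy-4-(1-methoxypropa-1,2-dien-1-yl)-3-[(Z)-pentadec-10-en-1-yl]-4-(trimethylsilyloxy)cyclobut-2-en-1-one (racemic), via Grignard reagent 11 (not isolated), via bromomagnesium carbinolate 12 (not isolated), via allylic trifluoroacetate 13 (not isolated)
Conditions: 5, Mg turnings, THF, 40 °C; then 10, THF, −78 °C; (CF3CO)2O, −78 → −20 °C; aq NaHCO3
Reagents that add atoms: water, O
Why: Grignard 1,2-addition to the only carbonyl group, then trifluoroacetylation, ionisation to the dimethoxy-stabilised cyclobutenyl cation and hydrolysis at the distal methoxy carbon (Stork–Danheiser-type carbonyl transposition, as used for regiocontrolled cyclobutenones) should place the chain on the sp2 carbon next to the carbinol carbon; a competing conjugate addition–elimination would give the same constitution, and the alkoxide is acylated cold so that no free acid meets the allenyl ether before the bicarbonate quench.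

**Step 5**
Reactants: 14 2-methoxy-4-(1-methoxypropa-1,2-dien-1-yl)-3-[(Z)-pentadec-10-en-1-yl]-4-(trimethylsilyloxy)cyclobut-2-en-1-one
Product: 15 4-hydroxy-2-methoxy-4-(1-methoxypropa-1,2-dien-1-yl)-3-[(Z)-pentadec-10-en-1-yl]cyclobut-2-en-1-one (racemic, used at once)
Conditions: TBAF, AcOH (1:1), THF, −20 → 0 °C
Reagents that add atoms: none
Why: Fluoride cleavage of the tertiary trimethylsilyl ether (desilylation), buffered with acetic acid so that neither a free alkoxide nor an acid is present that could open the ring early or hydrolyse the two enol ethers.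

**Step 6**
Reactants: 15 4-hydroxy-2-methoxy-4-(1-methoxypropa-1,2-dien-1-yl)-3-[(Z)-pentadec-10-en-1-yl]cyclobut-2-en-1-one
Product: 18 2,5-dimethoxy-3-methyl-6-[(Z)-pentadec-10-en-1-yl]cyclohexa-2,5-diene-1,4-dione, via dienylketene 16 (not isolated), via hydroxy quinone methide 17 (not isolated)
Conditions: PhMe (0.01 M, degassed), 80–100 °C
Reagents that add atoms: none
Why: Heating should open the cyclobutenone by a conrotatory 4π-electrocyclic ring opening in which the hydroxyl group rotates outward, so that the 1-methoxyallenyl group ends cis to the ketene in 16. A thermal disrotatory 6π-electrocyclisation then closes the only new ring, six-membered, by one σ bond between the ketene carbonyl carbon and the central allene carbon, which is the bond between the future C2 and the methyl-bearing C3, and gives the hydroxy ortho-quinone methide 17. Proton transfer from O–H to the exocyclic methylene (ketonisation of a dienol) then gives the para-quinone 18, turns the allene terminus into the ring methyl group and makes the whole change redox-neutral. The closest known reaction type is the Moore-type thermal ring expansion of squarate-derived 4-alkenyl-, 4-alkynyl- and 4-allenylcyclobutenones to hydroquinones, quinones and ortho-quinone methides. No stereocentre is formed and the racemic carbinol centre is erased. The step needs torquoselectivity (secured by the outward preference of the oxygen donor on the carbinol carbon), six-ring closure at the allene sp carbon (secured by the cis geometry and the electrophilic ketene carbon) and the substituent pattern (fixed by the order of additions in steps 3 and 4), and dilution should keep 17 from reacting bimolecularly before it tautomerises.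

**Step 7**
Reactants: 18 2,5-dimethoxy-3-methyl-6-[(Z)-pentadec-10-en-1-yl]cyclohexa-2,5-diene-1,4-dione
Product: 20 2,5-dihydroxy-3-methyl-6-[(Z)-pentadec-10-en-1-yl]cyclohexa-2,5-diene-1,4-dione, via disodium salt 19 (not isolated)
Conditions: 2 M aq NaOH, EtOH, Ar, rt → 50 °C; then 1 M HCl
Reagents that add atoms: sodium hydroxide, [Na+].[OH-]
Why: Hydroxide adds to each methoxy-bearing ring carbon and expels methoxide (addition–elimination hydrolysis of the two vinylogous methyl esters), the diolate is protonated on work-up, and the isolated (Z)-alkene is inert to aqueous base.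

**Compound list**

1 | hex-1-yne | CCCCC#C | starting material
2 | 1,9-dibromononane | BrCCCCCCCCCBr | starting material
3 | lithium hex-1-yn-1-ide | [Li]C#CCCCC | intermediate
4 | 15-bromopentadec-5-yne | CCCCC#CCCCCCCCCCBr | intermediate
5 | (Z)-15-bromopentadec-5-ene | CCCC/C=C\CCCCCCCCCBr | intermediate
6 | 1-methoxypropa-1,2-diene (methoxyallene) | COC=C=C | starting material
7 | 3,4-dimethoxycyclobut-3-ene-1,2-dione (dimethyl squarate) | COC1=C(OC)C(=O)C1=O | starting material
8 | 1-lithio-1-methoxypropa-1,2-diene | [Li]C(OC)=C=C | intermediate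
9 | lithium 2,3-dimethoxy-1-(1-methoxypropa-1,2-dien-1-yl)-4-oxocyclobut-2-en-1-olate (racemic) | COC1=C(OC)C([O-])(C(OC)=C=C)C1=O.[Li+] | intermediate
10 | 2,3-dimethoxy-4-(1-methoxypropa-1,2-dien-1-yl)-4-(trimethylsilyloxy)cyclobut-2-en-1-one (racemic) | COC1=C(OC)C(O[Si](C)(C)C)(C(OC)=C=C)C1=O | intermediate
11 | (Z)-pentadec-10-en-1-ylmagnesium bromide | CCCC/C=C\CCCCCCCCC[Mg]Br | intermediate
12 | bromomagnesium 2,3-dimethoxy-4-(1-methoxypropa-1,2-dien-1-yl)-1-[(Z)-pentadec-10-en-1-yl]-4-(trimethylsilyloxy)cyclobut-2-en-1-olate (diastereomer mixture) | COC1=C(OC)C(O[Mg]Br)(CCCCCCCCC/C=C\CCCC)C1(O[Si](C)(C)C)C(OC)=C=C | intermediate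
13 | 2,3-dimethoxy-4-(1-methoxypropa-1,2-dien-1-yl)-1-[(Z)-pentadec-10-en-1-yl]-4-(trimethylsilyloxy)cyclobut-2-en-1-yl trifluoroacetate (diastereomer mixture) | COC1=C(OC)C(OC(=O)C(F)(F)F)(CCCCCCCCC/C=C\CCCC)C1(O[Si](C)(C)C)C(OC)=C=C | intermediate
14 | 2-methoxy-4-(1-methoxypropa-1,2-dien-1-yl)-3-[(Z)-pentadec-10-en-1-yl]-4-(trimethylsilyloxy)cyclobut-2-en-1-one (racemic) | COC1=C(CCCCCCCCC/C=C\CCCC)C(O[Si](C)(C)C)(C(OC)=C=C)C1=O | intermediate
15 | 4-hydroxy-2-methoxy-4-(1-methoxypropa-1,2-dien-1-yl)-3-[(Z)-pentadec-10-en-1-yl]cyclobut-2-en-1-one (racemic) | COC1=C(CCCCCCCCC/C=C\CCCC)C(O)(C(OC)=C=C)C1=O | intermediate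
16 | (3E)-4-hydroxy-2,5-dimethoxy-3-[(Z)-pentadec-10-en-1-yl]hepta-1,3,5,6-tetraen-1-one | C=C=C(OC)/C(O)=C(CCCCCCCCC/C=C\CCCC)\C(OC)=C=O | intermediate
17 | 4-hydroxy-2,5-dimethoxy-6-methylidene-3-[(Z)-pentadec-10-en-1-yl]cyclohexa-2,4-dien-1-one | C=C1C(OC)=C(O)C(CCCCCCCCC/C=C\CCCC)=C(OC)C1=O | intermediate
18 | 2,5-dimethoxy-3-methyl-6-[(Z)-pentadec-10-en-1-yl]cyclohexa-2,5-diene-1,4-dione | COC1=C(C)C(=O)C(OC)=C(CCCCCCCCC/C=C\CCCC)C1=O | intermediate
19 | disodium 3-methyl-6-[(Z)-pentadec-10-en-1-yl]-1,4-benzoquinone-2,5-diolate | [Na+].[Na+].CCCC/C=C\CCCCCCCCCC1=C([O-])C(=O)C(C)=C([O-])C1=O | intermediate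
20 | 2,5-dihydroxy-3-methyl-6-[(Z)-pentadec-10-en-1-yl]cyclohexa-2,5-diene-1,4-dione | CCCC/C=C\CCCCCCCCCC1=C(O)C(=O)C(C)=C(O)C1=O | target

**Step count and risks**

Total step count: 7. Longest linear sequence: 6 steps (steps 1, 2, 4, 5, 6, 7 from hex-1-yne); step 3 is a one-step side branch from dimethyl squarate.

Steps most likely to fail:

1. Step 6. The transient hydroxy quinone methide may be consumed bimolecularly ([4+2] dimerisation, oxa-Michael addition of the tertiary hydroxyl of unreacted 15) before it ketonises, and a hydroxyl group may add to the ketene. The fallback sets out from 14 and comes back to the route at 18. The silyl ether 14 itself is heated (PhMe, 0.01 M, 90 °C), so that no O–H group is present during ring opening and ring closure. This should give the silyl dienol ether 2,5-dimethoxy-6-methylidene-3-[(Z)-pentadec-10-en-1-yl]-4-(trimethylsilyloxy)cyclohexa-2,4-dien-1-one F1. After cooling to −78 °C, TBAF/AcOH cleaves the Si–O bond and protonation at the exocyclic carbon gives 18; step 5 falls away.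

2. Step 4. The 1-methoxyallenyl enol ether may be trifluoroacetylated or protonated during the anhydride-triggered ionisation, and β-hydride reduction may compete with addition at the hindered carbonyl group. The fallback sets out from 7 and comes back to the route at 20; it replaces the methoxyallenyl group by an acid-insensitive prop-1-ynyl group and adds the missing oxygen afterwards.
   - Prop-1-ynyllithium (THF, −78 °C) adds to 7 and TMSCl traps the alkoxide as 2,3-dimethoxy-4-(prop-1-yn-1-yl)-4-(trimethylsilyloxy)cyclobut-2-en-1-one F2.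
   - Addition of 11 and the trifluoroacetic anhydride transposition give 2-methoxy-3-[(Z)-pentadec-10-en-1-yl]-4-(prop-1-yn-1-yl)-4-(trimethylsilyloxy)cyclobut-2-en-1-one F3, and buffered TBAF gives the carbinol 4-hydroxy-2-methoxy-3-[(Z)-pentadec-10-en-1-yl]-4-(prop-1-yn-1-yl)cyclobut-2-en-1-one F4.
   - Heating F4 in toluene at 110 °C (Moore rearrangement: ring opening, closure of the ketene carbon onto the distal alkyne carbon, hydrogen transfer from O–H) closes the same ring bond. It gives 2-methoxy-6-methyl-3-[(Z)-pentadec-10-en-1-yl]cyclohexa-2,5-diene-1,4-dione F5, which lacks only the oxygen on the ring C–H carbon.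
   - Nucleophilic epoxidation (H2O2, Na2CO3, aq THF, 0 °C) of the one quinone double bond without an oxygen substituent gives 3-methoxy-1-methyl-4-[(Z)-pentadec-10-en-1-yl]-7-oxabicyclo[4.1.0]hept-3-ene-2,5-dione F6 and leaves the isolated alkene alone.
   - 2 M NaOH then opens the epoxide by enolisation to the hydroxyquinone and hydrolyses the remaining methoxy group, and acidification of 19 gives 20.

3. Step 7. The hydrolysis may stall after the first methoxy group, because the resulting vinylogous carboxylate resists a second hydroxide addition, and prolonged heating in base may degrade the hydroxyquinone. The fallback sets out from 18 and comes back to the route at 20. LiCl (excess) in DMF at 100 °C attacks the O-methyl carbons instead of the ring carbons (Krapcho-type SN2 dealkylation of the vinylogous methyl esters). This gives dilithium 3-methyl-6-[(Z)-pentadec-10-en-1-yl]-1,4-benzoquinone-2,5-diolate F7, and dilute HCl then gives 20.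

**Further compounds**

F1 | step 6 | 2,5-dimethoxy-6-methylidene-3-[(Z)-pentadec-10-en-1-yl]-4-(trimethylsilyloxy)cyclohexa-2,4-dien-1-one | C=C1C(OC)=C(O[Si](C)(C)C)C(CCCCCCCCC/C=C\CCCC)=C(OC)C1=O
F2 | step 4 | 2,3-dimethoxy-4-(prop-1-yn-1-yl)-4-(trimethylsilyloxy)cyclobut-2-en-1-one (racemic) | CC#CC1(O[Si](C)(C)C)C(OC)=C(OC)C1=O
F3 | step 4 | 2-methoxy-3-[(Z)-pentadec-10-en-1-yl]-4-(prop-1-yn-1-yl)-4-(trimethylsilyloxy)cyclobut-2-en-1-one (racemic) | CC#CC1(O[Si](C)(C)C)C(CCCCCCCCC/C=C\CCCC)=C(OC)C1=O
F4 | step 4 | 4-hydroxy-2-methoxy-3-[(Z)-pentadec-10-en-1-yl]-4-(prop-1-yn-1-yl)cyclobut-2-en-1-one (racemic) | CC#CC1(O)C(CCCCCCCCC/C=C\CCCC)=C(OC)C1=O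
F5 | step 4 | 2-methoxy-6-methyl-3-[(Z)-pentadec-10-en-1-yl]cyclohexa-2,5-diene-1,4-dione | COC1=C(CCCCCCCCC/C=C\CCCC)C(=O)C=C(C)C1=O
F6 | step 4 | 3-methoxy-1-methyl-4-[(Z)-pentadec-10-en-1-yl]-7-oxabicyclo[4.1.0]hept-3-ene-2,5-dione (racemic) | COC1=C(CCCCCCCCC/C=C\CCCC)C(=O)C2OC2(C)C1=O
F7 | step 7 | dilithium 3-methyl-6-[(Z)-pentadec-10-en-1-yl]-1,4-benzoquinone-2,5-diolate | [Li+].[Li+].CCCC/C=C\CCCCCCCCCC1=C([O-])C(=O)C(C)=C([O-])C1=O
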